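**Plan**

- Dinklagein A is a 2-aryl-1-benzofuran (5-OH, 6-OMe, 7-prenyl, 3-hydroxy-5-methoxyphenyl at C2). It has no stereocentre and no stereogenic alkene, so no stereochemistry has to be set.
- Enabling feature: C2 carries both O1 and the aryl ring, so it can enter as a CBr2 carbon. One bromide is displaced by the C7a phenol oxygen and the other is kept for the biaryl bond.
- Retrosynthetic cuts: C2–C1' (Suzuki coupling), then O1–C2 (copper C–O coupling, furan ring), then C2=C3 (Ramirez olefination of a salicylaldehyde).
- The salicylaldehyde is cut at C3a–C3 (ortho-formylation) and C7–CH2 (carbamate-directed metalation and prenylation), back to a phenol made from vanillin by MOM protection and Dakin-type oxidation.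
- Forward: the fully substituted benzene ring is built first, the furan ring closes on it in step 8, and the resorcinol-type ring is attached last as its pinacol boronate, followed by removal of one MOM ether.

Key step: step 8

Remark: benzofuran numbering (O1, C2, C3, C3a, C4 to C7, C7a) is used for the target, and prenyl means 3-methylbut-2-en-1-yl. The phenol of the resorcinol-type fragment is assumed to need no protection in the borylation and the cross-coupling, both of which tolerate free phenols.

**Route**

Step 1
Reactants: 1 vanillin (4-hydroxy-3-methoxybenzaldehyde)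
Product: 2 3-methoxy-4-(methoxymethoxy)benzaldehyde
Conditions: MOMCl, iPr2NEt, CH2Cl2, 0 °C to rt
Reagents that add atoms: chloromethyl methyl ether (MOMCl), COCCl
Why: Williamson-type O-alkylation of the phenol with MOMCl under amine base is a routine MOM protection and leaves the aldehyde untouched.

Step 2
Reactants: 2 3-methoxy-4-(methoxymethoxy)benzaldehyde
Product: 4 3-methoxy-4-(methoxymethoxy)phenol, via aryl formate 3 (not isolated)
Conditions: mCPBA, CH2Cl2, 0 °C to rt; then K2CO3 (cat.), MeOH, rt
Reagents that add atoms: 3-chloroperoxybenzoic acid (mCPBA), OOC(=O)c1cccc(Cl)c1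
Why: Baeyer–Villiger (Dakin-type) oxidation of an electron-rich alkoxybenzaldehyde proceeds with aryl migration to the aryl formate, whose base-catalysed methanolysis frees the phenol while the MOM acetal is stable to both stages.

Step 3
Reactants: 4 3-methoxy-4-(methoxymethoxy)phenol
Product: 5 3-methoxy-4-(methoxymethoxy)phenyl N,N-diethylcarbamate
Conditions: NaH, THF, 0 °C; then ClC(O)NEt2, 0 °C to rt
Reagents that add atoms: N,N-diethylcarbamoyl chloride, CCN(CC)C(Cl)=O
Why: O-carbamoylation of the phenoxide (ArONa) installs the strongest oxygen-based directing group for ortho-metalation and keeps this oxygen distinct from the MOM-protected one.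

Step 4
Reactants: 5 3-methoxy-4-(methoxymethoxy)phenyl N,N-diethylcarbamate; 6 prenyl bromide (1-bromo-3-methylbut-2-ene)
Product: 9 3-methoxy-4-(methoxymethoxy)-2-(3-methylbut-2-en-1-yl)phenyl N,N-diethylcarbamate, via aryllithium 7 (not isolated), via arylcopper 8 (not isolated)
Conditions: s-BuLi, TMEDA, THF, −78 °C; CuBr·SMe2, −78 °C; prenyl bromide, −78 to 0 °C
Reagents that add atoms: prenyl bromide 6, CC(C)=CCBr
Why: Directed ortho-metalation takes place at the position flanked by the carbamate and the methoxy group, and transmetalation to copper at low temperature suppresses the anionic ortho-Fries shift and lets the arylcopper displace bromide at the primary terminus of prenyl bromide (copper-mediated allylic substitution).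

Step 5
Reactants: 9 3-methoxy-4-(methoxymethoxy)-2-(3-methylbut-2-en-1-yl)phenyl N,N-diethylcarbamate
Product: 10 3-methoxy-4-(methoxymethoxy)-2-(3-methylbut-2-en-1-yl)phenol
Conditions: LiAlH4, THF, reflux; then aq. KNaC4H4O6 (potassium sodium tartrate)
Reagents that add atoms: none
Why: LiAlH4 reduction of the aryl carbamate at its carbonyl expels the phenoxide, a standard non-acidic unmasking that avoids acid-induced cyclisation of the new phenol onto the neighbouring prenyl alkene and leaves the MOM ether intact.

Step 6
Reactants: 10 3-methoxy-4-(methoxymethoxy)-2-(3-methylbut-2-en-1-yl)phenol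
Product: 12 2-hydroxy-4-methoxy-5-(methoxymethoxy)-3-(3-methylbut-2-en-1-yl)benzaldehyde, via salicyl alcohol 11 (not isolated)
Conditions: MgCl2, Et3N, (CH2O)n, THF, reflux; then 1 M HCl work-up
Reagents that add atoms: paraformaldehyde (reacting as formaldehyde), C=O
Why: The magnesium-mediated ortho-formylation (Casnati–Skattebøl reaction) delivers formaldehyde within the ArOMgCl chelate only ortho to the phenol, and since a single ortho position is free the salicyl alcohol forms there and is oxidised in situ by hydride transfer to a second formaldehyde.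

Step 7
Reactants: 12 2-hydroxy-4-methoxy-5-(methoxymethoxy)-3-(3-methylbut-2-en-1-yl)benzaldehyde; 13 carbon tetrabromide
Product: 14 2-(2,2-dibromovinyl)-5-methoxy-4-(methoxymethoxy)-6-(3-methylbut-2-en-1-yl)phenol
Conditions: CBr4, PPh3, Et3N, CH2Cl2, 0 °C
Reagents that add atoms: carbon tetrabromide 13, BrC(Br)(Br)Br
Why: Ramirez dibromo-olefination (first stage of the Corey–Fuchs sequence) with the ylide Ph3P=CBr2 converts the aldehyde into the 1,1-dibromoalkene, a transformation known for unprotected salicylaldehydes when an amine buffer keeps the medium non-acidic.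

Step 8
Reactants: 14 2-(2,2-dibromovinyl)-5-methoxy-4-(methoxymethoxy)-6-(3-methylbut-2-en-1-yl)phenol
Product: 15 2-bromo-6-methoxy-5-(methoxymethoxy)-7-(3-methylbut-2-en-1-yl)-1-benzofuran
Conditions: CuI (5 mol%), K3PO4, THF, 80 °C, sealed tube, argon
Reagents that add atoms: none
Why: The phenoxide (ArOK) binds monovalent copper, which inserts into the C–Br bond cis to the arene to give a six-membered oxa-cupracycle of trivalent copper, and C–O reductive elimination then forms O1–C2 and releases the 2-bromobenzofuran. The closest known reaction type is the intramolecular Ullmann-type O-vinylation of 2-(2,2-dibromovinyl)phenols to 2-bromobenzofurans under CuI and phosphate base. The furan ring closes in a formally 5-endo-trig mode at the vinylic carbon, which the metal-templated pathway makes feasible where a direct addition–elimination would not be relied on. No stereocentre is created. The selectivity needed is between the two bromides and between the vinyl bromide and the prenyl alkene as partners for the phenol: geometry secures the first, because only the cis bromide can reach the copper-bound oxygen while the trans bromide stays as the C2 handle, and the absence of any oxidant or acid secures the second, so the neighbouring prenyl group is left alone.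

Step 9
Reactants: 16 3-bromo-5-methoxyphenol
Product: 17 3-methoxy-5-(4,4,5,5-tetramethyl-1,3,2-dioxaborolan-2-yl)phenol
Conditions: B2pin2, PdCl2(dppf) (3 mol%), KOAc, 1,4-dioxane, 90 °C
Reagents that add atoms: bis(pinacolato)diboron, CC1(C)OB(OC1(C)C)B1OC(C)(C)C(C)(C)O1
Why: Miyaura borylation of the aryl bromide under zerovalent palladium catalysis with the weak base KOAc tolerates a free phenol, so the hydroxyl needs no protection.

Step 10
Reactants: 15 2-bromo-6-methoxy-5-(methoxymethoxy)-7-(3-methylbut-2-en-1-yl)-1-benzofuran; 17 3-methoxy-5-(4,4,5,5-tetramethyl-1,3,2-dioxaborolan-2-yl)phenol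
Product: 18 3-methoxy-5-[6-methoxy-5-(methoxymethoxy)-7-(3-methylbut-2-en-1-yl)-1-benzofuran-2-yl]phenol
Conditions: Pd(PPh3)4 (5 mol%), K2CO3, 1,4-dioxane/H2O, 85 °C
Reagents that add atoms: boronate 17, COc1cc(O)cc(B2OC(C)(C)C(C)(C)O2)c1
Why: Suzuki–Miyaura coupling of the 2-bromobenzofuran, an activated heteroaryl bromide, with the arylboronic ester forms the C2–aryl bond, the phenol being carried as its phenoxide (ArOK) without interference.

Step 11
Reactants: 18 3-methoxy-5-[6-methoxy-5-(methoxymethoxy)-7-(3-methylbut-2-en-1-yl)-1-benzofuran-2-yl]phenol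
Product: 19 Dinklagein A, 2-(3-hydroxy-5-methoxyphenyl)-6-methoxy-7-(3-methylbut-2-en-1-yl)-1-benzofuran-5-ol
Conditions: HCl (1 M in MeOH), rt to 40 °C
Reagents that add atoms: none
Why: Acid-catalysed methanolysis cleaves the MOM acetal to the C5 phenol, and the prenyl group cannot cyclise because its ring neighbours are a methyl ether and the furan oxygen, not a free hydroxyl.

**Compound list**

1 | vanillin (4-hydroxy-3-methoxybenzaldehyde) | COc1cc(C=O)ccc1O | starting material
2 | 3-methoxy-4-(methoxymethoxy)benzaldehyde | COCOc1ccc(C=O)cc1OC | intermediate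
3 | 3-methoxy-4-(methoxymethoxy)phenyl formate | COCOc1ccc(OC=O)cc1OC | intermediate (not isolated)
4 | 3-methoxy-4-(methoxymethoxy)phenol | COCOc1ccc(O)cc1OC | intermediate
5 | 3-methoxy-4-(methoxymethoxy)phenyl N,N-diethylcarbamate | CCN(CC)C(=O)Oc1ccc(OCOC)c(OC)c1 | intermediate
6 | prenyl bromide (1-bromo-3-methylbut-2-ene) | CC(C)=CCBr | starting material
7 | [6-(diethylcarbamoyloxy)-2-methoxy-3-(methoxymethoxy)phenyl]lithium | CCN(CC)C(=O)Oc1ccc(OCOC)c(OC)c1[Li] | intermediate (not isolated)
8 | [6-(diethylcarbamoyloxy)-2-methoxy-3-(methoxymethoxy)phenyl]copper | CCN(CC)C(=O)Oc1ccc(OCOC)c(OC)c1[Cu] | intermediate (not isolated)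
9 | 3-methoxy-4-(methoxymethoxy)-2-(3-methylbut-2-en-1-yl)phenyl N,N-diethylcarbamate | CCN(CC)C(=O)Oc1ccc(OCOC)c(OC)c1CC=C(C)C | intermediate
10 | 3-methoxy-4-(methoxymethoxy)-2-(3-methylbut-2-en-1-yl)phenol | COCOc1ccc(O)c(CC=C(C)C)c1OC | intermediate
11 | 2-(hydroxymethyl)-5-methoxy-4-(methoxymethoxy)-6-(3-methylbut-2-en-1-yl)phenol (present as its chloromagnesium salt) | COCOc1cc(CO)c(O)c(CC=C(C)C)c1OC | intermediate (not isolated)
12 | 2-hydroxy-4-methoxy-5-(methoxymethoxy)-3-(3-methylbut-2-en-1-yl)benzaldehyde | COCOc1cc(C=O)c(O)c(CC=C(C)C)c1OC | intermediate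
13 | carbon tetrabromide | BrC(Br)(Br)Br | starting material
14 | 2-(2,2-dibromovinyl)-5-methoxy-4-(methoxymethoxy)-6-(3-methylbut-2-en-1-yl)phenol | COCOc1cc(C=C(Br)Br)c(O)c(CC=C(C)C)c1OC | intermediate
15 | 2-bromo-6-methoxy-5-(methoxymethoxy)-7-(3-methylbut-2-en-1-yl)-1-benzofuran | COCOc1cc2cc(Br)oc2c(CC=C(C)C)c1OC | intermediate
16 | 3-bromo-5-methoxyphenol | COc1cc(O)cc(Br)c1 | starting material
17 | 3-methoxy-5-(4,4,5,5-tetramethyl-1,3,2-dioxaborolan-2-yl)phenol | COc1cc(O)cc(B2OC(C)(C)C(C)(C)O2)c1 | intermediate
18 | 3-methoxy-5-[6-methoxy-5-(methoxymethoxy)-7-(3-methylbut-2-en-1-yl)-1-benzofuran-2-yl]phenol | COCOc1cc2cc(-c3cc(O)cc(OC)c3)oc2c(CC=C(C)C)c1OC | intermediate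
19 | Dinklagein A | COc1cc(O)cc(-c2cc3cc(O)c(OC)c(CC=C(C)C)c3o2)c1 | target

**Step count**

Total steps: 11. Longest linear sequence: 10 (steps 1 to 8, 10 and 11, from vanillin); step 9 is the one-step side branch.

**Steps most likely to fail**

Step 4. The arylmetal may be captured through the tertiary terminus of the prenyl electrophile. Capture may also be slow enough that the carbamoyl group migrates to carbon (anionic ortho-Fries shift) as the mixture warms. The fallback sets out from 5. The same lithiation to 7 is quenched at −78 °C with allyl bromide, which is symmetrical and fast, to give 2-allyl-3-methoxy-4-(methoxymethoxy)phenyl N,N-diethylcarbamate F1. Olefin cross-metathesis of F1 with excess 2-methyl-2-butene, using second-generation Grubbs catalyst (H2IMes)(PCy3)Cl2Ru=CHPh in CH2Cl2 at 40 °C, then builds the prenyl group. The route is rejoined at 9.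

Step 7. The free phenol may be tied up by the bromophosphonium species formed alongside the ylide. Traces of HBr may also cleave the MOM acetal or close the phenol onto the adjacent prenyl alkene. The fallback sets out from 12. The phenol is capped with Ac2O and pyridine to give 2-formyl-5-methoxy-4-(methoxymethoxy)-6-(3-methylbut-2-en-1-yl)phenyl acetate F2. Ramirez olefination of F2 (CBr4, PPh3, CH2Cl2, 0 °C) gives 2-(2,2-dibromovinyl)-5-methoxy-4-(methoxymethoxy)-6-(3-methylbut-2-en-1-yl)phenyl acetate F3. Methanolysis of the acetate with K2CO3 in MeOH at rt then releases the phenol. The route is rejoined at 14.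

Step 8. Copper insertion at the hindered, electron-rich phenoxide may stall. On prolonged heating the remaining C2 bromide may be lost by protodebromination or by intermolecular coupling with unreacted phenoxide. The fallback sets out from 14 together with boronate 17 and changes the order of bond formation in one flask under palladium catalysis (Pd(OAc)2, SPhos, K3PO4, toluene/H2O, 90 °C). Suzuki coupling at the more accessible trans bromide first gives (Z)-2-[2-bromo-2-(3-hydroxy-5-methoxyphenyl)ethenyl]-5-methoxy-4-(methoxymethoxy)-6-(3-methylbut-2-en-1-yl)phenol F4, which is not isolated. Its cis bromide then undergoes palladium-catalysed intramolecular C–O coupling to close the furan ring. The bromobenzofuran 15 is bypassed and the route is rejoined at 18.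

**Further compounds**

F1 | step 4 | 2-allyl-3-methoxy-4-(methoxymethoxy)phenyl N,N-diethylcarbamate | CCN(CC)C(=O)Oc1ccc(OCOC)c(OC)c1CC=C
F2 | step 7 | 2-formyl-5-methoxy-4-(methoxymethoxy)-6-(3-methylbut-2-en-1-yl)phenyl acetate | CC(=O)Oc1c(C=O)cc(OCOC)c(OC)c1CC=C(C)C
F3 | step 7 | 2-(2,2-dibromovinyl)-5-methoxy-4-(methoxymethoxy)-6-(3-methylbut-2-en-1-yl)phenyl acetate | CC(=O)Oc1c(C=C(Br)Br)cc(OCOC)c(OC)c1CC=C(C)C
F4 | step 8 | (Z)-2-[2-bromo-2-(3-hydroxy-5-methoxyphenyl)ethenyl]-5-methoxy-4-(methoxymethoxy)-6-(3-methylbut-2-en-1-yl)phenol | COCOc1cc(/C=C(\Br)c2cc(O)cc(OC)c2)c(O)c(CC=C(C)C)c1OC
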